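**Retrosynthetic overview**

1. Building blocks: 5-methylbenzene-1,2,3-triol 1 (ring A, bought) and all-E geranylgeraniol 2 together hold all 27 carbons and all three oxygens of the target.
2. Aryl–CH2 disconnection: Friedel–Crafts geranylgeranylation of the C2v-symmetric triol 1 (its two free ring positions are equivalent) gives the open-chain prenyl triol 3, the chemical counterpart of the prenyltransferase step.
3. O1–C2 disconnection of the target 4: a catalyst-controlled, tocopherol-cyclase-like protonation of the 2',3'-alkene of 3 with 6-endo capture by the ortho hydroxyl forms ring B and sets C2 as (S) in one step.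
4. Ring order: ring A is present from 1; ring B (the dihydropyran) is the only ring formed, in the last step; no protecting groups are used.

The chiral acid is used as whichever antipode gives the (2S)-chromane; the sense of induction is to be established on the first run (chiral HPLC, CD), and both antipodes are made the same way from the corresponding BINOL.

**Route**

Step 1
Reactants: 1 5-methylbenzene-1,2,3-triol (3 equiv); 2 (2E,6E,10E)-3,7,11,15-tetramethylhexadeca-2,6,10,14-tetraen-1-ol (all-E geranylgeraniol, 1 equiv)
Product: 3 5-methyl-4-[(2E,6E,10E)-3,7,11,15-tetramethylhexadeca-2,6,10,14-tetraen-1-yl]benzene-1,2,3-triol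
Conditions: BF3·OEt2 (0.3 equiv), degassed 1,4-dioxane, Ar, 23 °C, 2 added over 4 h, then 12 h; aq. NaHCO3/Na2S2O4 work-up
Reagents that add atoms: none
Why: Friedel–Crafts allylation in which BF3 ionises the allylic alcohol and the electron-rich triol attacks through one of its two symmetry-equivalent free positions (C4 = C6), so only one regioisomer can form; attack at the primary allyl terminus keeps the 2E alkene, excess 1 and the donor solvent dioxane limit dialkylation, polyene cyclisation and premature racemic ring closure, water is the only co-product, and no stereocentre is formed.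

Step 2
Reactants: 3 5-methyl-4-[(2E,6E,10E)-3,7,11,15-tetramethylhexadeca-2,6,10,14-tetraen-1-yl]benzene-1,2,3-triol
Product: 4 (2S)-2,5-dimethyl-2-[(3E,7E)-4,8,12-trimethyltrideca-3,7,11-trien-1-yl]-3,4-dihydro-2H-chromene-7,8-diol
Conditions: IDPi acid HN[P(=NSO2CF3)(O2Ar*)]2, Ar* = 3,3'-bis[3,5-bis(trifluoromethyl)phenyl]-1,1'-binaphthyl-2,2'-diyl (5 mol%, enantiomer as required for 4), CHCl3/cyclohexane 1:1 (0.05 M), Ar, 0 → 23 °C, 48 h; Et3N quench
Reagents that add atoms: none
Why: Proposed new method: the confined, strongly acidic imidodiphosphorimidate protonates C2' of the proximal (2E)-alkene while its basic sulfonyl/imide site holds the C3-OH by a hydrogen bond, so that O–C3' bond formation is concerted but asynchronous (anti addition, Markovnikov, 6-endo) and occurs on one enantioface inside the chiral pocket, setting C2 as (S); only the C3-OH is ortho to the chain, and the three remote alkenes have no internal nucleophile and are not ionised in a non-ionising solvent at or below room temperature; the closest known reactions are the IDPi-catalysed asymmetric intramolecular hydroalkoxylation of unactivated alkenes to cyclic ethers and the racemic acid-catalysed chromanol ring closure of prenylated hydroquinones, an isomerisation that sets nothing free.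

**Compound list**

1 | 5-methylbenzene-1,2,3-triol (5-methylpyrogallol) | Cc1cc(O)c(O)c(O)c1 | starting material
2 | (2E,6E,10E)-3,7,11,15-tetramethylhexadeca-2,6,10,14-tetraen-1-ol (all-E geranylgeraniol) | CC(C)=CCC/C(C)=C/CC/C(C)=C/CC/C(C)=C/CO | starting material
3 | 5-methyl-4-[(2E,6E,10E)-3,7,11,15-tetramethylhexadeca-2,6,10,14-tetraen-1-yl]benzene-1,2,3-triol | CC(C)=CCC/C(C)=C/CC/C(C)=C/CC/C(C)=C/Cc1c(C)cc(O)c(O)c1O | intermediate
4 | (2S)-2,5-dimethyl-2-[(3E,7E)-4,8,12-trimethyltrideca-3,7,11-trien-1-yl]-3,4-dihydro-2H-chromene-7,8-diol | CC(C)=CCC/C(C)=C/CC/C(C)=C/CC[C@@]1(C)CCc2c(C)cc(O)c(O)c2O1 | target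

**Step count and risks**

Total step count: 2. Longest linear sequence: 2 steps (1 + 2 → 3 → 4).

The route has only two steps, so both are ranked; there is no third step.

Most likely to fail, step 2. The acid may protonate a remote alkene and start a polyene cyclisation, the free catechol may bind the catalyst, or the enantiomeric excess may be low. The fallback sets out from 3 and comes back at 4, moving stereocontrol from catalysis to separation. Triol 3 is closed without stereocontrol (p-TsOH·H2O 10 mol%, toluene, 60 °C, Ar) to rac-2,5-dimethyl-2-[(3E,7E)-4,8,12-trimethyltrideca-3,7,11-trien-1-yl]-3,4-dihydro-2H-chromene-7,8-diol F1. The enantiomers are then separated by preparative HPLC or SFC on a cellulose tris(3,5-dimethylphenylcarbamate) phase. The (2S)-fraction is 4, and the (2R)-2,5-dimethyl-2-[(3E,7E)-4,8,12-trimethyltrideca-3,7,11-trien-1-yl]-3,4-dihydro-2H-chromene-7,8-diol F2 is set aside.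

Second, step 1. The yield is expected to be modest because of dialkylation, some 2Z isomer from allyl-cation leakage and partial racemic ring closure. The fallback sets out from 1 and 2 and comes back at 3, replacing the electrophilic substitution by a directed metalation and SN2 coupling. Triol 1 is converted (NaH, MOMCl, DMF, 0 °C) into 1,2,3-tris(methoxymethoxy)-5-methylbenzene F3. Alcohol 2 is converted (PBr3, Et2O, −10 °C) into (2E,6E,10E)-1-bromo-3,7,11,15-tetramethylhexadeca-2,6,10,14-tetraene F4. Ortho-lithiation of F3 (n-BuLi, THF, 0 °C; the two positions next to a methoxymethoxy group are again equivalent) gives [2,3,4-tris(methoxymethoxy)-6-methylphenyl]lithium F5, which is not isolated. It is alkylated with F4 (CuBr·SMe2 10 mol%, −78 → 0 °C) at the primary carbon with retention of the 2E alkene to give 1,2,3-tris(methoxymethoxy)-5-methyl-4-[(2E,6E,10E)-3,7,11,15-tetramethylhexadeca-2,6,10,14-tetraen-1-yl]benzene F6. Mild acetal cleavage (HCl 1 M in MeOH, 23 °C, stopped before any ring closure) returns 3.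

**Further compounds**

F1 | step 2 | rac-2,5-dimethyl-2-[(3E,7E)-4,8,12-trimethyltrideca-3,7,11-trien-1-yl]-3,4-dihydro-2H-chromene-7,8-diol | CC(C)=CCC/C(C)=C/CC/C(C)=C/CCC1(C)CCc2c(C)cc(O)c(O)c2O1
F2 | step 2 | (2R)-2,5-dimethyl-2-[(3E,7E)-4,8,12-trimethyltrideca-3,7,11-trien-1-yl]-3,4-dihydro-2H-chromene-7,8-diol | CC(C)=CCC/C(C)=C/CC/C(C)=C/CC[C@]1(C)CCc2c(C)cc(O)c(O)c2O1
F3 | step 1 | 1,2,3-tris(methoxymethoxy)-5-methylbenzene | Cc1cc(OCOC)c(OCOC)c(OCOC)c1
F4 | step 1 | (2E,6E,10E)-1-bromo-3,7,11,15-tetramethylhexadeca-2,6,10,14-tetraene | CC(C)=CCC/C(C)=C/CC/C(C)=C/CC/C(C)=C/CBr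
F5 | step 1 | [2,3,4-tris(methoxymethoxy)-6-methylphenyl]lithium | [Li]c1c(C)cc(OCOC)c(OCOC)c1OCOC
F6 | step 1 | 1,2,3-tris(methoxymethoxy)-5-methyl-4-[(2E,6E,10E)-3,7,11,15-tetramethylhexadeca-2,6,10,14-tetraen-1-yl]benzene | CC(C)=CCC/C(C)=C/CC/C(C)=C/CC/C(C)=C/Cc1c(C)cc(OCOC)c(OCOC)c1OCOC
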